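The runs are simulated with made-up constants; scatter was added.

- Amounts first: every flask below holds c(substrate) at 1.0 M and c(partner) at 1.20 M, and c(free catalyst) is what varies, so we reckon how fast each loading makes target.

| flask | substrate | partner | free catalyst | remark | time |
|---|---|---|---|---|---|
| zeta | 1 M | 1.2 M | 74 mM | run made earlier |  |
| gamma | 1 M | 1.2 M | 980 mM | run made earlier |  |
| ash | 1.0 M | 1.20 M | 50 mM |  | 3.0 h |
| maple | 1.0 M | 1.20 M | 100 mM |  | 3.0 h |
| alder | 1.0 M | 1.20 M | 200 mM |  | 3.0 h |
| cedar | 1.0 M | 1.20 M | 400 mM |  | 3.0 h |
| larch | 1.0 M | 1.20 M | 800 mM |  | 3.0 h |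

| run | time / h | target / % | substrate / % |
|---|---|---|---|
| zeta | 0.417 | 4 | 93 |
| zeta | 0.833 | 9 | 88 |
| zeta | 1.33 | 21 | 76 |
| zeta | 1.50 | 15 | 75 |
| zeta | 2.00 | 22 | 71 |
| zeta | 2.50 | 30 | 63 |
| zeta | 3.00 | 31 | 54 |
| gamma | 0.417 | 29 | 56 |
| gamma | 0.833 | 45 | 29 |
| gamma | 1.33 | 52 | 12 |
| gamma | 1.50 | 51 | 12 |
| gamma | 2.00 | 56 | 3 |
| gamma | 2.50 | 54 | 4 |
| gamma | 3.00 | 56 | 3 |

(scatter of a reading: 2 percentage points)

- a species is counted by the substrate in it: one side product counts as two
- the earlier runs were read with a standard deviation of 2 percentage points
- reactions considered so far: partner + free catalyst -> catalyst intermediate A; catalyst intermediate A -> catalyst intermediate B; substrate + catalyst intermediate B -> catalyst intermediate C; catalyst intermediate C <-> free catalyst + target; partner -> decomposed reagent; substrate + target -> side product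
- "hardly changes" means that all values lie within two and a half points (for a concentration: within two and a half percent of the largest)

- amount of target at the end, in percent of the substrate charged for ash, maple, alder, cedar, larch, in this order
- how the row runs (hardly changes / rises, then falls / falls, then rises / rises all the way / falls all the way)

- In zeta, 54% of the substrate remains at 3.00 h, which gives kappa = 2.78 /M/h, the pseudo-first-order decay constant of substrate divided by the charged c(free catalyst); it is a reading and carries the scatter of 2 percentage points.
- For ash, kappa puts the starting rate of substrate use at 0.139 M/h, with no lag counted.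
- The first slowing is the loss of substrate: on this reckoning the rate in ash is down to 65.9% of its start by 3.0 h.
- The second factor is a share: in zeta, 67.4% of the substrate used stands as target at 3.00 h, so we scale the target made by that share.
- A third factor shows in gamma: its first reading, at 0.417 h, gives 1.42 /M/h, about half of kappa, though that value covers a shorter time as well as a higher loading.
- Our own reckoning gives 23.0% of target for ash, 38.1% for maple and 65.0% for cedar, each with the kappa and the share of zeta, so the third factor is not counted in them.
- Gamma reads 56% at 3.00 h, less than that cedar figure, so we expect a row that rises, then falls.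
- The forecast gives 23%, 37%, 54%, 62% and 59%, with the shape "rises, then falls", and says: “Target should peak near 400 mM at about 60 %”. Its cedar point lies below ours.
- The flask gives 22.9%, 38.8%, 57.8%, 69.7% and 61.2%, with the shape "rises, then falls".

    partner + free catalyst → catalyst intermediate A (k = 0.00280 /M/s)
    catalyst intermediate A → catalyst intermediate B (k = 0.00570 /s)
    substrate + catalyst intermediate B → catalyst intermediate C (k = 0.00100 /M/s)
    catalyst intermediate C ⇌ free catalyst + target (K = 0.600 M, k = 0.120 /s)
    partner → decomposed reagent (k = 2.40 × 10⁻⁵ /s)
    substrate + target → side product (k = 4.30 × 10⁻⁵ /M/s)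

- In ash at 3.00 h, target is made 3.09 times faster than it is used up, each step taken net, and the substrate left is 67% against 65.9% from kappa. In maple, kappa gives 43.5% of the substrate left at 3.00 h, and the flask holds 47%.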